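## Retrosynthetic overview

- Target 16 comes from carbinol 15 by acetylation, and 15 from dihydrobenzofuran 14 by oxidation with (NH4)2Ce(NO3)6. The plan rests on one feature: the acetate oxygen sits on side-chain carbon C2′, which is joined through C1′ to ring carbon C6, next to the C1 carbonyl. The atoms O, C2′, C1′, C6 and C1 can therefore first form a five-membered ether ring (ring B of a 2,3-dihydrobenzofuran), whose aryl C1–O bond is cut when ring A is oxidised to the quinone.
- 14 comes from vinyl ether 11 by cross-metathesis with 1-undecene 12 and diimide reduction; the vinyl group is the handle for the C11 chain.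
- 11 comes from phenol carbonate 10 by palladium-catalysed asymmetric intramolecular allylic etherification, which makes the O–C2′ bond, the only stereocentre and ring B in one step.
- 10 comes from allylphenol 7 and bis(carbonate) 9 by cross-metathesis; 7 comes from aldehyde 1 by Baeyer–Villiger oxidation, O-allylation with 4 and Claisen rearrangement; 9 comes from diol 8.
- Ring order: aromatic ring A is present from 1; ring B is closed in step 6 and opened again in step 9, when ring A becomes the quinone.

Key step: step 6

Remark: which antipode of the ligand gives (S)-11 in a 5-exo phenol closure cannot be predicted with certainty, so it is chosen by trial, and the configuration is to be checked at 15 (Mosher esters).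

## Route

Step 1
Reactants: 1 2,4-dimethoxybenzaldehyde
Product: 3 2,4-dimethoxyphenol, via 2,4-dimethoxyphenyl formate 2 (not isolated)
Conditions: mCPBA, CH2Cl2, 0 °C to rt; aq. NaHCO3 wash; then K2CO3 (cat.), MeOH, rt
Reagents that add atoms: 3-chloroperoxybenzoic acid (mCPBA), OOC(=O)c1cccc(Cl)c1
Why: Baeyer–Villiger (Dakin-type) oxidation, in which the electron-rich aryl group migrates in the Criegee adduct to give the aryl formate, whose methanolysis frees the phenol.

Step 2
Reactants: 3 2,4-dimethoxyphenol; 4 allyl bromide
Product: 5 1-(allyloxy)-2,4-dimethoxybenzene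
Conditions: K2CO3, acetone, reflux
Reagents that add atoms: none
Why: Williamson ether synthesis, the phenoxide being O-alkylated by the primary allylic bromide in an SN2 reaction.

Step 3
Reactants: 5 1-(allyloxy)-2,4-dimethoxybenzene
Product: 7 2-allyl-4,6-dimethoxyphenol, via 6-allyl-2,4-dimethoxycyclohexa-2,4-dien-1-one 6 (not isolated)
Conditions: N,N-diethylaniline, 195 °C, argon
Reagents that add atoms: none
Why: Aromatic Claisen rearrangement, whose [3,3] shift can only end at the one free ortho carbon (the other ortho position and the para position carry methoxy groups), followed by tautomerisation of the dienone to the phenol.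

Step 4
Reactants: 8 cis-but-2-ene-1,4-diol
Product: 9 (Z)-but-2-ene-1,4-diyl dimethyl bis(carbonate)
Conditions: ClCO2Me, pyridine, CH2Cl2, 0 °C to rt
Reagents that add atoms: methyl chloroformate, COC(=O)Cl
Why: Carbonate formation by acylation of both primary allylic alcohols with the chloroformate and pyridine as base, leaving the cis double bond untouched.

Step 5
Reactants: 7 2-allyl-4,6-dimethoxyphenol; 9 (Z)-but-2-ene-1,4-diyl dimethyl bis(carbonate) (3 equiv)
Product: 10 (E)-4-(2-hydroxy-3,5-dimethoxyphenyl)but-2-en-1-yl methyl carbonate
Conditions: second-generation Grubbs catalyst RuCl2(=CHPh)(PCy3)(H2IMes) (5 mol%), CH2Cl2, 40 °C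
Reagents that add atoms: none
Why: Olefin cross-metathesis in which the terminal allyl arene exchanges its CH2 terminus for one half of the symmetric internal olefin used in excess, the (E)-isomer being expected to predominate as the more stable product and the free phenol and carbonate being tolerated by the ruthenium carbene.

Step 6
Reactants: 10 (E)-4-(2-hydroxy-3,5-dimethoxyphenyl)but-2-en-1-yl methyl carbonate
Product: 11 (S)-5,7-dimethoxy-2-vinyl-2,3-dihydrobenzofuran
Conditions: Pd2(dba)3·CHCl3 (2 mol%), N,N′-(trans-cyclohexane-1,2-diyl)bis[2-(diphenylphosphino)benzamide] (6 mol%, whichever enantiomer gives the (S) product), AcOH (1 equiv), CH2Cl2, rt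
Reagents that add atoms: none
Why: Zerovalent palladium bound to the chiral diphosphine ionises the allylic methyl carbonate (loss of CO2 and methoxide, the latter buffered by AcOH) to a cationic π-allylpalladium complex, and the phenol oxygen attacks the internal allyl terminus on the face opposite the metal, forming the O–C2 bond. The closest known reaction type is the palladium-catalysed asymmetric allylic alkylation with phenol oxygen nucleophiles (intramolecular Tsuji–Trost etherification) that gives 2-vinylchromans and 2-alkenyl-2,3-dihydrobenzofurans. Ring B closes in the 5-exo mode, the 7-endo closure to a benzoxepine being disfavoured by ring size. The new stereocentre C2 is set by the ligand: the two diastereomeric π-allyl complexes interconvert by π–σ–π isomerisation at the unsubstituted CH2 terminus faster than they cyclise, and the chiral pocket lets one of them close faster (Curtin–Hammett control), so the ligand of the required handedness should give the (S)-ether. The step needs enantioselectivity and branched regioselectivity; the first rests on the ligand and the second on the two-atom tether between the phenol oxygen and the allyl unit, while O- over C-alkylation is secured because both ortho positions and the para position of the phenol are substituted.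

Step 7
Reactants: 11 (S)-5,7-dimethoxy-2-vinyl-2,3-dihydrobenzofuran; 12 1-undecene (4 equiv)
Product: 13 (S,E)-5,7-dimethoxy-2-(undec-1-en-1-yl)-2,3-dihydrobenzofuran
Conditions: second-generation Grubbs catalyst RuCl2(=CHPh)(PCy3)(H2IMes) (5 mol%), CH2Cl2, 40 °C
Reagents that add atoms: none
Why: Olefin cross-metathesis of the vinyl group (a secondary allylic ether, slow to homodimerise) with an excess of the terminal alkene should give the (E)-disubstituted olefin without touching the stereocentre.

Step 8
Reactants: 13 (S,E)-5,7-dimethoxy-2-(undec-1-en-1-yl)-2,3-dihydrobenzofuran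
Product: 14 (R)-5,7-dimethoxy-2-undecyl-2,3-dihydrobenzofuran
Conditions: TsNHNH2 (excess), NaOAc, DME/H2O, reflux
Reagents that add atoms: none
Why: Diimide reduction, the concerted syn transfer of two hydrogens from HN=NH made in the flask, saturates the alkene without the hydrogenolysis of the allylic C–O bond that H2 over palladium on carbon would risk, and the descriptor changes from S to R only because the saturated chain now ranks below the benzylic CH2.

Step 9
Reactants: 14 (R)-5,7-dimethoxy-2-undecyl-2,3-dihydrobenzofuran
Product: 15 (R)-2-(2-hydroxytridecyl)-6-methoxy-1,4-benzoquinone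
Conditions: (NH4)2Ce(NO3)6 (2.5 equiv), MeCN/H2O, 0 °C
Reagents that add atoms: water, O
Why: Oxidative dealkylation of a para-dialkoxyarene by tetravalent cerium, in which two one-electron oxidations with addition of water at C5 and C7a expel methanol and cleave the aryl C–O bond of ring B, so that the former ring oxygen stays on C2′ as the carbinol with retention because no bond to the stereocentre is broken.

Step 10
Reactants: 15 (R)-2-(2-hydroxytridecyl)-6-methoxy-1,4-benzoquinone
Product: 16 (R)-1-(5-methoxy-3,6-dioxocyclohexa-1,4-dien-1-yl)tridecan-2-yl acetate
Conditions: Ac2O, pyridine, DMAP (cat.), CH2Cl2, 0 °C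
Reagents that add atoms: acetic anhydride, CC(=O)OC(C)=O
Why: Acylation of the secondary alcohol with acetic anhydride under nucleophilic catalysis by DMAP at low temperature, which the methoxyquinone should tolerate and which leaves the C–O bond and hence the configuration intact.

## Compound list

1 | 2,4-dimethoxybenzaldehyde | COc1ccc(C=O)c(OC)c1 | starting material
2 | 2,4-dimethoxyphenyl formate | COc1ccc(OC=O)c(OC)c1 | intermediate
3 | 2,4-dimethoxyphenol | COc1ccc(O)c(OC)c1 | intermediate
4 | allyl bromide | C=CCBr | starting material
5 | 1-(allyloxy)-2,4-dimethoxybenzene | C=CCOc1ccc(OC)cc1OC | intermediate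
6 | 6-allyl-2,4-dimethoxycyclohexa-2,4-dien-1-one | C=CCC1C=C(OC)C=C(OC)C1=O | intermediate
7 | 2-allyl-4,6-dimethoxyphenol | C=CCc1cc(OC)cc(OC)c1O | intermediate
8 | cis-but-2-ene-1,4-diol | OC/C=C\CO | starting material
9 | (Z)-but-2-ene-1,4-diyl dimethyl bis(carbonate) | COC(=O)OC/C=C\COC(=O)OC | intermediate
10 | (E)-4-(2-hydroxy-3,5-dimethoxyphenyl)but-2-en-1-yl methyl carbonate | COc1cc(OC)c(O)c(C/C=C/COC(=O)OC)c1 | intermediate
11 | (S)-5,7-dimethoxy-2-vinyl-2,3-dihydrobenzofuran | C=C[C@@H]1Cc2cc(OC)cc(OC)c2O1 | intermediate
12 | 1-undecene | C=CCCCCCCCCC | starting material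
13 | (S,E)-5,7-dimethoxy-2-(undec-1-en-1-yl)-2,3-dihydrobenzofuran | CCCCCCCCC/C=C/[C@@H]1Cc2cc(OC)cc(OC)c2O1 | intermediate
14 | (R)-5,7-dimethoxy-2-undecyl-2,3-dihydrobenzofuran | CCCCCCCCCCC[C@@H]1Cc2cc(OC)cc(OC)c2O1 | intermediate
15 | (R)-2-(2-hydroxytridecyl)-6-methoxy-1,4-benzoquinone | CCCCCCCCCCC[C@H](CC1=CC(=O)C=C(OC)C1=O)O | intermediate
16 | (R)-1-(5-methoxy-3,6-dioxocyclohexa-1,4-dien-1-yl)tridecan-2-yl acetate | CCCCCCCCCCC[C@H](CC1=CC(=O)C=C(OC)C1=O)OC(C)=O | target

## Step count and risks

Total step count: 10. Longest linear sequence: 9 steps (1 → 3 → 5 → 7 → 10 → 11 → 13 → 14 → 15 → 16); step 4 is a one-step side branch.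

**Step 6.** What may go wrong: poor enantiofacial discrimination if the short tether makes ring closure compete with π–σ–π equilibration, erosion of enantiomeric purity by re-ionisation of the allylic aryl ether product, and β-hydride elimination of the π-allyl complex to a diene. Fallback: the stereocentre is set by hydrolytic kinetic resolution of a terminal epoxide instead, and the temporary ring is given up. The fallback sets out from 7 and rejoins the route at 15, before step 10. Phenol 7 is methylated (MeI, K2CO3, acetone) to 1-allyl-2,3,5-trimethoxybenzene F1 and epoxidised (mCPBA, NaHCO3, CH2Cl2) to racemic 2-(2,3,5-trimethoxybenzyl)oxirane F2. F2 is resolved with H2O (0.55 equiv) and (salen)Co(OAc), the acetate of the trivalent cobalt complex of N,N′-bis(3,5-di-tert-butylsalicylidene)cyclohexane-1,2-diamine, the catalyst antipode being chosen so that (S)-2-(2,3,5-trimethoxybenzyl)oxirane F3 is the epoxide left unhydrolysed. Opening at the terminal carbon with C10H21MgBr and CuI (cat.) in THF at −30 °C should give (R)-1-(2,3,5-trimethoxyphenyl)tridecan-2-ol F4; the descriptor changes only through the priority switch. Oxidation with (NH4)2Ce(NO3)6 in MeCN/H2O at 0 °C then removes the two para-related methyl groups as methanol and gives 15.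

**Step 9.** What may go wrong: attack of water at C7 instead of C5 leading to the ortho-quinone, over-oxidation or nitration of the very electron-rich ring, and incomplete collapse of ring B. Fallback: the oxidation is split into an anodic methoxylation and a separate hydrolysis, with no chemical oxidant. The fallback sets out from 14 and rejoins the route at 15. Constant-current electrolysis of 14 (platinum anode, KOH, MeOH, 0 °C, undivided cell) should give the quinone bis(ketal) (2R)-5,5,7,7a-tetramethoxy-2-undecyl-2,3,5,7a-tetrahydrobenzofuran F5 as a mixture of epimers at C7a. Mild hydrolysis (1 M HCl, acetone, rt) releases both carbonyl groups and opens ring B to give 15.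

**Step 5.** What may go wrong: migration of the allyl double bond into conjugation with the ring through ruthenium hydride species, slowing of the catalyst by the electron-rich ortho-hydroxy group, and incomplete E/Z control. Fallback: the metathesis is run on a silyl ether and the phenol is released afterwards. The fallback sets out from 7 and rejoins the route at 10, before step 6. Silylation (tert-butyldimethylsilyl chloride, imidazole, DMF) gives (2-allyl-4,6-dimethoxyphenoxy)(tert-butyl)dimethylsilane F6. Cross-metathesis with 9 under the conditions of step 5 gives (E)-4-[2-(tert-butyldimethylsilyloxy)-3,5-dimethoxyphenyl]but-2-en-1-yl methyl carbonate F7. Bu4NF buffered with AcOH in THF at 0 °C then frees the phenol to give 10.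

Further compounds
F1 | step 6 | 1-allyl-2,3,5-trimethoxybenzene | C=CCc1cc(OC)cc(OC)c1OC
F2 | step 6 | racemic 2-(2,3,5-trimethoxybenzyl)oxirane | COc1cc(CC2CO2)c(OC)c(OC)c1
F3 | step 6 | (S)-2-(2,3,5-trimethoxybenzyl)oxirane | C1[C@H](Cc2cc(OC)cc(OC)c2OC)O1
F4 | step 6 | (R)-1-(2,3,5-trimethoxyphenyl)tridecan-2-ol | CCCCCCCCCCC[C@H](Cc1cc(OC)cc(OC)c1OC)O
F5 | step 9 | (2R)-5,5,7,7a-tetramethoxy-2-undecyl-2,3,5,7a-tetrahydrobenzofuran | CCCCCCCCCCC[C@@H]1CC2=CC(OC)(OC)C=C(OC)C2(OC)O1
F6 | step 5 | (2-allyl-4,6-dimethoxyphenoxy)(tert-butyl)dimethylsilane | C=CCc1cc(OC)cc(OC)c1O[Si](C)(C)C(C)(C)C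
F7 | step 5 | (E)-4-[2-(tert-butyldimethylsilyloxy)-3,5-dimethoxyphenyl]but-2-en-1-yl methyl carbonate | COC(=O)OC/C=C/Cc1cc(OC)cc(OC)c1O[Si](C)(C)C(C)(C)C
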